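## Analysis of the target

The target is a hydroazulene (bicyclo[5.3.0]decene). Cyclopentane ring A (C1–C5) is fused through the C1–C5 bond to cycloheptene ring B (C1, C5, C6, C7, C8, C9, C10). In the numbering used here C1 is the quaternary fusion carbon with a methyl group, C4 the tertiary carbinol with the isopropyl group, C6 carries the 4-hydroxybenzoate, C8=C9 is the trisubstituted alkene (methyl on C8) and C10 carries the 3-methylbutanoate.

There are five stereocentres: C1, C4, C5, C6 and C10 (8aS, 3S, 3aS, 4R and 8R in azulene numbering). With the face of H5 called β, the ring fusion is trans (C1 methyl α), the C4 hydroxyl is β (isopropyl α), the C6 oxygen is α (1,3-anti to the C4 hydroxyl) and the C10 oxygen is β (trans to the C1 methyl). The α-face of ring A therefore carries three neighbouring groups (C1 methyl, the C5–C6 bond, isopropyl), so C5 sits in a crowded arrangement that has to be set under kinetic control.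

Sensitive elements are the secondary, allylic, neopentyl ester at C10, the free phenol, and the tertiary alcohol β to C6, which invites retro-aldol cleavage or elimination whenever C6 is a ketone; the two secondary alcohols also need different acyl groups. The hard parts are the quaternary centre C1 between two stereogenic carbons, the seven-membered ring, and the delivery of three oxygens to defined faces.

The strategy rests on ring B. C5–C6 can be read as an alkyne and C1, C10, C9, C8, C7 as a vinylcyclopropane, with C2–C4 of ring A as the tether. One metal-catalysed (5+2) cycloaddition then closes both rings and leaves alkenes C5=C6 and C9=C10 where the C6 oxygen and the C10 oxygen/C8=C9 unit have to be developed.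

## Retrosynthetic reasoning

**Acyl groups.** The phenol of 33 is unmasked last from aryl acetate 32, because a free phenol would compete in every acylation. The C10 ester is cut next (32 from allylic alcohol 31) and the C6 ester earlier (26 from diol 25). This order means each acylation meets only one free secondary alcohol; the tertiary C4 hydroxyl is too hindered to interfere.

**C10–O and C8=C9.** The allylic alcohol 31 is traced to the C9=C10 alkene of 26 by an oxygen transposition: 31 from hydroxy selenide 29, 29 from β-epoxide 27, 27 from 26. The cut is made here because C9=C10 is exactly what the cycloaddition leaves. The geometry decides the method. The cycloaddition delivers H8 on the α-face, while the C10 oxygen must be β. An ene-type oxygenation would put oxygen on the face of H8, so it is excluded. Epoxidation on the β-face, anti opening at C9 and syn elimination of the selenoxide with the α-H8 gives the required antarafacial relationship.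

**C6–O and C5–H.** Diol 25 comes from β-hydroxy ketone 24 by hydroxyl-directed reduction, which sets the C6 oxygen anti to the C4 hydroxyl. Ketone 24 comes from syn-diol 23, and 23 from the C5=C6 alkene of 20 through the C4–O-tethered hydrosilane 21. The tether is chosen because H5 must enter cis to the C4 oxygen, on the more hindered face, and cannot be corrected later. An intermolecular hydroboration would prefer the less substituted C9=C10. An acid-induced epoxide rearrangement risks 1,2-shifts from C4 and C6. Alcohol 20 is the desilylated cycloadduct 19.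

**Key disconnection.** In 19 the bonds C1–C5 and C6–C7 are cut and the cyclopropane bond C7–C9 is restored, which opens both rings to the acyclic enyne 18. The gain is that ring A, ring B and the quaternary centre C1 arise in one step from a chain with only one stereocentre on the tether (C4) and a stereodefined vinylcyclopropane. The forward reaction must cleave the unsubstituted cyclopropane bond and add to the alkene face that puts the C1 methyl trans to the C4 oxygen. For an E-alkene this requires the (1R,2R)-cyclopropane, and it leaves H8 α.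

**Alkyne and cyclopropyl–alkenyl bond.** The ethynyl group of 18 is traced to the CH2–CHO arm of aldehyde 16 (no change in carbon count), so C5 and C6 come from the starting ring. Aldehyde 16 comes from the primary silyl ether 15. Compound 15 is cut at the C9–C10 bond into alkenyl iodide 9 and cyclopropyltrifluoroborate 14. A stereoretentive cross-coupling joins a geometrically pure alkene and an enantiomerically enriched cyclopropane without touching either. A carbonyl olefination of a methyl ketone would not control the C1=C10 geometry.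

**C1 methyl and ring opening.** Alkenyl iodide 9 is cut at the C1–CH3 bond back to terminal alkyne 7 (syn carbometalation fixes the E geometry). Alkyne 7 comes from methyl ketone 5, and 5 through keto alcohol 4 from the ring alkene of silyl ether 2, that is from (R)-terpinen-4-ol 1. The ring alkene carbons of 1 become C1 and C6, and its carbinol carbon is C4 with the correct configuration and both arms of the right length. The aldehyde terminus is reduced and protected at once so that ketone and aldehyde are never exposed to base together.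

**Cyclopropane fragment.** Trifluoroborate 14 is traced through the auxiliary-bearing boronate 12 to (E)-propenylboronic acid 10 and tartramide 11. The cyclopropane methylene is added to the alkene face selected by the auxiliary.

## Alternatives that were turned down

**Alternative 1:** C1–C10 and C5–C6 are made by an enone–alkene [2+2] photocycloaddition between a methylcyclopentenone and a cyclic bis(silyl) enediol ether. The cyclobutane C6–C10 bond of photoadduct A1 is then cleaved to open ring B.
- For: the carbon skeleton with quaternary C1 arises in two operations from simple achiral partners, and C6 and C10 arrive already oxygenated. On brevity of skeleton assembly it is stronger than the chosen route.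
- Against: A1 is racemic, so a single enantiomer needs resolution or an external chiral influence. The cyclobutane fusion is necessarily cis, which places H5 cis to the C1 methyl, whereas the target is trans-fused; the correction would have to be made at a C5 flanked by two carbonyls. Isopropyl must still be added to the C4 ketone on the right face. The C6 and C10 ketones must be told apart and reduced to opposite faces, and C8=C9 must be introduced by dehydrogenation.
- Comparison: the chosen route is longer to the bicycle but takes C4 from the chiral pool, sets C1 from a defined cyclopropane, and distinguishes C6 from C10 through two different alkenes.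

**Alternative 2:** C6–C7 and C1–C10 are made by cyclopropanation of a silyloxydiene with a ring A vinylcarbenoid (chiral dirhodium tetracarboxylate catalysis), followed by Cope rearrangement of the cis-divinylcyclopropane to A2.
- For: convergent, with strong precedent for the tandem process. A2 already contains C8=C9 and the C10 oxygen, which the chosen route needs three steps to develop; on this point the alternative is clearly stronger.
- Against: C6 carries a carboxyl carbon where the target has oxygen, so a carbon must be excised and replaced. The Cope step has to build the quaternary C1 from a tetrasubstituted ring alkene through a boat transition state next to the silyloxy-bearing terminus. The diazo partner with the C4 stereocentre needs a long preparation. C5 would still have to be set by conjugate reduction of a tetrasubstituted enoate.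
- Comparison: the chosen route keeps C6 as a CH of an alkene that is oxygenated directly, and reaches its cyclisation precursor from a terpene alcohol.

**Alternative 3:** C1–C5 and C8–C9 are made by an intramolecular (4+3) cycloaddition of an oxyallyl cation (from a tertiary α-chloroketone with an alkoxide base in a fluorinated alcohol) onto a tethered silyloxydiene, giving A3.
- For: both rings and C1 in one step, with oxygen at C10 (ketone) and C6 (enol ether) on the correct carbons. The oxidation pattern after the key step is better than in the chosen route.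
- Against: ring-fusion control (C1 against C5) in such stepwise cation–diene closures is usually modest, and C8 is uncontrolled. The precursor needs a geometrically defined silyloxydiene, a tertiary chloroketone and the C4 centre in one chain. The C10 ketone must later be reduced by hydride entering syn to the C1 methyl. C5 lies α to a C6 ketone and β to the C4 oxygen and is therefore at risk.
- Comparison: the chosen route trades a less oxidised cycloadduct for a cycloaddition whose facial course is fixed by a stereocentre in the five-carbon unit.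

Key step: step 11

Assumption 1: (R)-terpinen-4-ol is taken as the commercially available, enantiomerically enriched material; its enantiomeric purity is checked before use.

Assumption 2: the (R,R)-tartramide auxiliary is taken to deliver the (1R,2R)-cyclopropylboronate; if the sense of induction is the opposite, the (S,S)-diamide is used with no other change.

## Route

Step 1
Reactants: 1 (R)-terpinen-4-ol
Product: 2 triethyl{[(1R)-4-methyl-1-(propan-2-yl)cyclohex-3-en-1-yl]oxy}silane
Conditions: Et3SiOTf, 2,6-lutidine, CH2Cl2, 0 °C to rt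
Reagents that add atoms: triethylsilyl trifluoromethanesulfonate, CC[Si](CC)(CC)OS(=O)(=O)C(F)(F)F
Why: Silylation of a hindered tertiary alcohol with a silyl triflate and a hindered pyridine base; the stereocentre is untouched and the ether prevents hemiketal formation and retro-aldol chemistry after ring cleavage.

Step 2
Reactants: 2 triethyl{[(1R)-4-methyl-1-(propan-2-yl)cyclohex-3-en-1-yl]oxy}silane
Product: 4 (5R)-7-hydroxy-5-(propan-2-yl)-5-[(triethylsilyl)oxy]heptan-2-one, via keto aldehyde 3 (not isolated)
Conditions: O3, CH2Cl2, −78 °C; PPh3, −78 °C to rt; then NaBH(OAc)3, AcOH (cat.), rt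
Reagents that add atoms: ozone, [O-][O+]=O
Why: Ozonolysis of the trisubstituted ring alkene gives the keto aldehyde, and NaBH(OAc)3 reduces aldehydes but not unactivated ketones. The two termini are thus differentiated before any base is used, which matters because the 1,6-keto aldehyde would cyclise by aldol reaction under basic conditions.

Step 3
Reactants: 4 (5R)-7-hydroxy-5-(propan-2-yl)-5-[(triethylsilyl)oxy]heptan-2-one
Product: 5 (5R)-5-(propan-2-yl)-5,7-bis[(triethylsilyl)oxy]heptan-2-one
Conditions: Et3SiCl, imidazole, CH2Cl2, 0 °C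
Reagents that add atoms: chlorotriethylsilane, CC[Si](Cl)(CC)CC
Why: Standard silylation of a primary alcohol; a primary triethylsilyl ether is chosen because it can later be oxidised directly to the aldehyde while the tertiary one stays.

Step 4
Reactants: 5 (5R)-5-(propan-2-yl)-5,7-bis[(triethylsilyl)oxy]heptan-2-one
Product: 7 (5R)-5-(propan-2-yl)-5,7-bis[(triethylsilyl)oxy]hept-1-yne, via enol phosphate 6 (not isolated)
Conditions: LiN(iPr)2 (1.1 equiv), THF, −78 °C; ClP(O)(OEt)2, −78 °C to rt; then LiN(iPr)2 (2.3 equiv), −78 °C to rt; H2O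
Reagents that add atoms: none
Why: Negishi conversion of a methyl ketone into a terminal alkyne: kinetic deprotonation at the methyl group, O-phosphorylation, then base-induced elimination of diethyl phosphate from the 1,1-disubstituted enol phosphate.

Step 5
Reactants: 7 (5R)-5-(propan-2-yl)-5,7-bis[(triethylsilyl)oxy]hept-1-yne
Product: 9 (1E,5R)-1-iodo-2-methyl-5-(propan-2-yl)-5,7-bis[(triethylsilyl)oxy]hept-1-ene, via alkenylalane 8 (not isolated)
Conditions: Me3Al (2.5 equiv), Cp2ZrCl2 (0.25 equiv), CH2Cl2, 0 °C to rt; then I2, THF, −30 to 0 °C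
Reagents that add atoms: trimethylaluminium, C[Al](C)C; iodine, II
Why: Zirconium-catalysed methylalumination (Negishi carboalumination) adds methyl and aluminium syn across the terminal alkyne with the metal at the terminus. Iodinolysis with retention gives the E-alkenyl iodide, which fixes the C1=C10 geometry.

Step 6
Reactants: 10 (E)-prop-1-en-1-ylboronic acid; 11 (2R,3R)-2,3-dihydroxy-N,N,N',N'-tetramethylbutanediamide
Product: 12 (4R,5R)-N,N,N',N'-tetramethyl-2-[(1E)-prop-1-en-1-yl]-1,3,2-dioxaborolane-4,5-dicarboxamide
Conditions: MgSO4, CH2Cl2, rt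
Reagents that add atoms: none
Why: Reversible esterification of a boronic acid with a 1,2-diol, driven by removal of water; it installs the chiral auxiliary.

Step 7
Reactants: 12 (4R,5R)-N,N,N',N'-tetramethyl-2-[(1E)-prop-1-en-1-yl]-1,3,2-dioxaborolane-4,5-dicarboxamide
Product: 14 potassium trifluoro[(1R,2R)-2-methylcyclopropyl]borate, via cyclopropylboronate 13 (not isolated)
Conditions: Zn(Cu), CH2I2, Et2O, reflux; then KHF2, MeOH/H2O, rt; recrystallisation
Reagents that add atoms: diiodomethane, ICI; potassium hydrogen difluoride, [K+].F[H-]F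
Why: Simmons–Smith cyclopropanation is stereospecific (E-alkene gives the trans-cyclopropane) and the amide groups of the tartrate auxiliary direct the zinc carbenoid to one face of the alkenylboronate. KHF2 exchanges the labile auxiliary for fluoride and gives a crystalline salt whose recrystallisation should raise the enantiomeric purity.

Step 8
Reactants: 9 (1E,5R)-1-iodo-2-methyl-5-(propan-2-yl)-5,7-bis[(triethylsilyl)oxy]hept-1-ene; 14 potassium trifluoro[(1R,2R)-2-methylcyclopropyl]borate
Product: 15 (1E,5R)-2-methyl-1-[(1R,2R)-2-methylcyclopropyl]-5-(propan-2-yl)-5,7-bis[(triethylsilyl)oxy]hept-1-ene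
Conditions: Pd(OAc)2 (5 mol%), RuPhos (10 mol%), K2CO3, toluene/H2O (10:1), 85 °C
Reagents that add atoms: none
Why: Suzuki–Miyaura coupling of a cyclopropyltrifluoroborate with an alkenyl iodide; the alkene geometry and the configuration of the cyclopropyl carbon are both retained. Partial loss of the primary silyl ether under the aqueous base would be harmless, since the free alcohol is oxidised in the next step as well.

Step 9
Reactants: 15 (1E,5R)-2-methyl-1-[(1R,2R)-2-methylcyclopropyl]-5-(propan-2-yl)-5,7-bis[(triethylsilyl)oxy]hept-1-ene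
Product: 16 (3R,6E)-6-methyl-7-[(1R,2R)-2-methylcyclopropyl]-3-(propan-2-yl)-3-[(triethylsilyl)oxy]hept-6-enal
Conditions: (COCl)2, DMSO, CH2Cl2, −78 to −40 °C; Et3N, −78 to 0 °C
Reagents that add atoms: none
Why: Swern conditions cleave a primary triethylsilyl ether and oxidise it to the aldehyde in one operation, while the hindered tertiary silyl ether survives. The non-acidic medium spares the vinylcyclopropane.

Step 10
Reactants: 16 (3R,6E)-6-methyl-7-[(1R,2R)-2-methylcyclopropyl]-3-(propan-2-yl)-3-[(triethylsilyl)oxy]hept-6-enal
Product: 18 triethyl{[(3S,6E)-6-methyl-7-[(1R,2R)-2-methylcyclopropyl]-3-(propan-2-yl)hept-6-en-1-yn-3-yl]oxy}silane, via enol nonaflate 17 (not isolated)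
Conditions: C4F9SO2F, phosphazene base P2-Et, DMF, −20 °C to rt
Reagents that add atoms: none
Why: One-pot conversion of an enolisable aldehyde into a terminal alkyne through its alkenyl nonaflate (O-sulfonylation of the enolate, then elimination of nonaflate by the same phosphazene base). The carbon count is unchanged, so the ethynyl group sits directly on C4.

Step 11
Reactants: 18 triethyl{[(3S,6E)-6-methyl-7-[(1R,2R)-2-methylcyclopropyl]-3-(propan-2-yl)hept-6-en-1-yn-3-yl]oxy}silane
Product: 19 triethyl{[(3S,6R,8aR)-6,8a-dimethyl-3-(propan-2-yl)-1,2,3,5,6,8a-hexahydroazulen-3-yl]oxy}silane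
Conditions: [Rh(CO)2Cl]2 (5 mol%), 1,2-dichloroethane (0.02 M), 70 °C
Reagents that add atoms: none
Why: This is a rhodium-catalysed intramolecular (5+2) cycloaddition of a tethered alkyne and vinylcyclopropane, a known reaction class that also accepts trisubstituted alkenes. Monovalent rhodium binds alkyne and alkene on one face and oxidative coupling forms C1–C5, giving a trivalent rhodacyclopentene; ring A thereby closes as a five-membered ring by C–C bond formation between the internal alkyne carbon and the alkene terminus across the three-atom tether. The cyclopropylcarbinyl–rhodium unit then opens by cleavage of C7–C9 to an eight-membered rhodacycle, and C6–C7 reductive elimination closes the seven-membered ring B and releases the catalyst; if cyclopropane cleavage precedes alkyne insertion the stereochemical outcome is the same. The trans methyl group points away from the metal in the reactive s-cis conformer, so the unsubstituted C7–C9 bond is cleaved, as is general for trans-2-substituted vinylcyclopropanes. In that conformer C7 and C8 lie on opposite faces of the alkene, so the metal can reach C7 from one face only; with the E-alkene and the (1R,2R)-cyclopropane this is the face that gives the 8aR centre (C1 methyl trans to the C4 oxygen), so the new stereocentre C1 is controlled by the cyclopropane carbon C9, which is consumed. The C4 substituents support this fold, since the bulkier isopropyl group lies on the side away from the forming rhodacycle, and the quaternary propargylic carbon favours ring closure. C8 is carried through unchanged and ends with H8 on the α-face, syn to the C1 methyl, which the later oxygen transposition uses. The step needs cycloaddition to outrun alkyne oligomerisation (hence high dilution) and needs the bond-cleavage selectivity described above.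

Step 12
Reactants: 19 triethyl{[(3S,6R,8aR)-6,8a-dimethyl-3-(propan-2-yl)-1,2,3,5,6,8a-hexahydroazulen-3-yl]oxy}silane
Product: 20 (3S,6R,8aR)-6,8a-dimethyl-3-(propan-2-yl)-1,2,3,5,6,8a-hexahydroazulen-3-ol
Conditions: Bu4NF, THF, 50 °C
Reagents that add atoms: none
Why: Fluoride cleavage of the tertiary silyl ether; it frees the hydroxyl that anchors the next two stereocentres.

Step 13
Reactants: 20 (3S,6R,8aR)-6,8a-dimethyl-3-(propan-2-yl)-1,2,3,5,6,8a-hexahydroazulen-3-ol
Product: 21 {[(3S,6R,8aR)-6,8a-dimethyl-3-(propan-2-yl)-1,2,3,5,6,8a-hexahydroazulen-3-yl]oxy}dimethylsilane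
Conditions: ClSiMe2H, Et3N, DMAP (cat.), CH2Cl2, 0 °C to rt
Reagents that add atoms: chlorodimethylsilane, C[SiH](C)Cl
Why: Silylation of the tertiary alcohol with a chlorohydrosilane places an Si–H bond on the β-face next to C5=C6.

Step 14
Reactants: 21 {[(3S,6R,8aR)-6,8a-dimethyl-3-(propan-2-yl)-1,2,3,5,6,8a-hexahydroazulen-3-yl]oxy}dimethylsilane
Product: 23 (3S,3aS,4S,6R,8aR)-6,8a-dimethyl-3-(propan-2-yl)-1,2,3,3a,4,5,6,8a-octahydroazulene-3,4-diol, via oxasilolane 22 (not isolated)
Conditions: Pt2[(CH2=CHSiMe2)2O]3 (1 mol% Pt), toluene (0.01 M), 60 °C; then H2O2 (30%), KF, KHCO3, THF/MeOH, rt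
Reagents that add atoms: hydrogen peroxide, OO
Why: Platinum-catalysed intramolecular hydrosilylation of an allylic alcohol silyl ether closes a five-membered oxasilolane by syn addition of Si–H across C5=C6 from the face of the C4 oxygen. This puts H5 on the β-face (new stereocentre C5, controlled by the tether) and silicon on C6; Tamao oxidation then replaces C–Si by C–OH with retention.

Step 15
Reactants: 23 (3S,3aS,4S,6R,8aR)-6,8a-dimethyl-3-(propan-2-yl)-1,2,3,3a,4,5,6,8a-octahydroazulene-3,4-diol
Product: 24 (3S,3aR,6R,8aR)-3-hydroxy-6,8a-dimethyl-3-(propan-2-yl)-2,3,3a,5,6,8a-hexahydroazulen-4(1H)-one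
Conditions: Dess–Martin periodinane, NaHCO3, CH2Cl2, 0 °C to rt
Reagents that add atoms: none
Why: Buffered Dess–Martin oxidation of the secondary alcohol; the tertiary alcohol is inert and the β-hydroxy ketone sees neither base nor strong acid, so C5 is not epimerised and no retro-aldol cleavage occurs.

Step 16
Reactants: 24 (3S,3aR,6R,8aR)-3-hydroxy-6,8a-dimethyl-3-(propan-2-yl)-2,3,3a,5,6,8a-hexahydroazulen-4(1H)-one
Product: 25 (3S,3aS,4R,6R,8aR)-6,8a-dimethyl-3-(propan-2-yl)-1,2,3,3a,4,5,6,8a-octahydroazulene-3,4-diol
Conditions: Me4NBH(OAc)3, MeCN/AcOH (1:1), −30 °C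
Reagents that add atoms: none
Why: Evans–Saksena reduction: the acetoxyborohydride exchanges onto the C4 hydroxyl and delivers hydride intramolecularly to the β-face of the C6 carbonyl, giving the 1,3-anti diol with the C6 hydroxyl α.

Step 17
Reactants: 25 (3S,3aS,4R,6R,8aR)-6,8a-dimethyl-3-(propan-2-yl)-1,2,3,3a,4,5,6,8a-octahydroazulene-3,4-diol
Product: 26 (3S,3aS,4R,6R,8aR)-3-hydroxy-6,8a-dimethyl-3-(propan-2-yl)-1,2,3,3a,4,5,6,8a-octahydroazulen-4-yl 4-(acetyloxy)benzoate
Conditions: 4-acetoxybenzoyl chloride, pyridine, DMAP, CH2Cl2, 0 °C to rt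
Reagents that add atoms: 4-(acetyloxy)benzoyl chloride, CC(=O)Oc1ccc(cc1)C(Cl)=O
Why: DMAP-catalysed acylation of the only secondary alcohol; the hindered tertiary alcohol does not react and the phenol is carried as its acetate.

Step 18
Reactants: 26 (3S,3aS,4R,6R,8aR)-3-hydroxy-6,8a-dimethyl-3-(propan-2-yl)-1,2,3,3a,4,5,6,8a-octahydroazulen-4-yl 4-(acetyloxy)benzoate
Product: 27 C9–C10 β-epoxide of 26 (epoxide oxygen cis to H5 and to the C4 hydroxyl)
Conditions: mCPBA, NaHCO3, CH2Cl2, 0 °C
Reagents that add atoms: 3-chloroperoxybenzoic acid, OOC(=O)c1cccc(Cl)c1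
Why: Peracid (Prilezhaev) epoxidation of the only remaining alkene. In the trans-fused cycloheptene the axial C1 methyl shields the α-face, so oxygen should enter from the β-face, possibly assisted by hydrogen bonding to the β C4 hydroxyl.

Step 19
Reactants: 27 C9–C10 β-epoxide of 26
Product: 29 10β-hydroxy-9α-(phenylselanyl) derivative of 26 (C9–C10 saturated), via silyloxy selenide 28 (not isolated)
Conditions: PhSeSiMe3, ZnI2 (10 mol%), CH2Cl2, 0 °C to rt; then citric acid, MeOH, rt
Reagents that add atoms: trimethyl(phenylselanyl)silane, C[Si](C)(C)[Se]c1ccccc1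
Why: Lewis-acid-promoted opening of an epoxide by a silyl selenide is an anti SN2 process. Attack takes place at C9 from the α-face because C10 is neopentyl, and mild acidic methanolysis removes the trimethylsilyl group (including any adventitious silyl ether at C4).

Step 20
Reactants: 29 10β-hydroxy-9α-(phenylselanyl) derivative of 26
Product: 31 (3S,3aS,4R,8R,8aS)-3,8-dihydroxy-6,8a-dimethyl-3-(propan-2-yl)-1,2,3,3a,4,5,8,8a-octahydroazulen-4-yl 4-(acetyloxy)benzoate, via selenoxide 30 (not isolated)
Conditions: H2O2 (30%), pyridine, THF, 0 °C to rt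
Reagents that add atoms: none
Why: Oxidation to the selenoxide and syn elimination complete the conversion of an epoxide into an allylic alcohol. Selenoxides eliminate away from a β-hydroxyl, and on that side the syn hydrogen is the α-H8, so C8=C9 forms and C10 keeps its β-oxygen.

Step 21
Reactants: 31 (3S,3aS,4R,8R,8aS)-3,8-dihydroxy-6,8a-dimethyl-3-(propan-2-yl)-1,2,3,3a,4,5,8,8a-octahydroazulen-4-yl 4-(acetyloxy)benzoate
Product: 32 (3S,3aS,4R,8R,8aS)-3-hydroxy-6,8a-dimethyl-8-[(3-methylbutanoyl)oxy]-3-(propan-2-yl)-1,2,3,3a,4,5,8,8a-octahydroazulen-4-yl 4-(acetyloxy)benzoate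
Conditions: 3-methylbutanoyl chloride, pyridine, DMAP, CH2Cl2, rt
Reagents that add atoms: 3-methylbutanoyl chloride, CC(C)CC(Cl)=O
Why: DMAP-catalysed acylation of the secondary allylic alcohol, the only unhindered hydroxyl left; the tertiary alcohol stays free.

Step 22
Reactants: 32 (3S,3aS,4R,8R,8aS)-3-hydroxy-6,8a-dimethyl-8-[(3-methylbutanoyl)oxy]-3-(propan-2-yl)-1,2,3,3a,4,5,8,8a-octahydroazulen-4-yl 4-(acetyloxy)benzoate
Product: 33 (3S,3aS,4R,8R,8aS)-3-hydroxy-6,8a-dimethyl-8-[(3-methylbutanoyl)oxy]-3-(propan-2-yl)-1,2,3,3a,4,5,8,8a-octahydroazulen-4-yl 4-hydroxybenzoate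
Conditions: pyrrolidine (1.5 equiv), CH2Cl2, 0 °C
Reagents that add atoms: none
Why: Aryl acetates undergo aminolysis far faster than alkyl esters or alkyl benzoates, so a secondary amine at low temperature should release the phenol and leave both other esters intact.

## Compound list

1 | (R)-terpinen-4-ol, (1R)-4-methyl-1-(propan-2-yl)cyclohex-3-en-1-ol | CC1=CC[C@@](O)(C(C)C)CC1 | starting material
2 | triethyl{[(1R)-4-methyl-1-(propan-2-yl)cyclohex-3-en-1-yl]oxy}silane | CC1=CC[C@@](O[Si](CC)(CC)CC)(C(C)C)CC1 | intermediate
3 | (3R)-6-oxo-3-(propan-2-yl)-3-[(triethylsilyl)oxy]heptanal | O=CC[C@@](O[Si](CC)(CC)CC)(C(C)C)CCC(C)=O | intermediate (not isolated)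
4 | (5R)-7-hydroxy-5-(propan-2-yl)-5-[(triethylsilyl)oxy]heptan-2-one | OCC[C@@](O[Si](CC)(CC)CC)(C(C)C)CCC(C)=O | intermediate
5 | (5R)-5-(propan-2-yl)-5,7-bis[(triethylsilyl)oxy]heptan-2-one | CC[Si](CC)(CC)OCC[C@@](O[Si](CC)(CC)CC)(C(C)C)CCC(C)=O | intermediate
6 | diethyl (5R)-5-(propan-2-yl)-5,7-bis[(triethylsilyl)oxy]hept-1-en-2-yl phosphate | CC[Si](CC)(CC)OCC[C@@](O[Si](CC)(CC)CC)(C(C)C)CCC(=C)OP(=O)(OCC)OCC | intermediate (not isolated)
7 | (5R)-5-(propan-2-yl)-5,7-bis[(triethylsilyl)oxy]hept-1-yne | CC[Si](CC)(CC)OCC[C@@](O[Si](CC)(CC)CC)(C(C)C)CCC#C | intermediate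
8 | dimethyl[(1E,5R)-2-methyl-5-(propan-2-yl)-5,7-bis[(triethylsilyl)oxy]hept-1-en-1-yl]alumane | CC[Si](CC)(CC)OCC[C@@](O[Si](CC)(CC)CC)(C(C)C)CC/C(C)=C/[Al](C)C | intermediate (not isolated)
9 | (1E,5R)-1-iodo-2-methyl-5-(propan-2-yl)-5,7-bis[(triethylsilyl)oxy]hept-1-ene | CC[Si](CC)(CC)OCC[C@@](O[Si](CC)(CC)CC)(C(C)C)CC/C(C)=C/I | intermediate
10 | (E)-prop-1-en-1-ylboronic acid | C/C=C/B(O)O | starting material
11 | (2R,3R)-2,3-dihydroxy-N,N,N',N'-tetramethylbutanediamide | CN(C)C(=O)[C@H](O)[C@@H](O)C(=O)N(C)C | starting material
12 | (4R,5R)-N,N,N',N'-tetramethyl-2-[(1E)-prop-1-en-1-yl]-1,3,2-dioxaborolane-4,5-dicarboxamide | CN(C)C(=O)[C@@H]1OB(/C=C/C)O[C@H]1C(=O)N(C)C | intermediate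
13 | (4R,5R)-N,N,N',N'-tetramethyl-2-[(1R,2R)-2-methylcyclopropyl]-1,3,2-dioxaborolane-4,5-dicarboxamide | CN(C)C(=O)[C@@H]1OB([C@@H]2C[C@H]2C)O[C@H]1C(=O)N(C)C | intermediate (not isolated)
14 | potassium trifluoro[(1R,2R)-2-methylcyclopropyl]borate | [K+].F[B-](F)(F)[C@@H]1C[C@H]1C | intermediate
15 | (1E,5R)-2-methyl-1-[(1R,2R)-2-methylcyclopropyl]-5-(propan-2-yl)-5,7-bis[(triethylsilyl)oxy]hept-1-ene | CC[Si](CC)(CC)OCC[C@@](O[Si](CC)(CC)CC)(C(C)C)CC/C(C)=C/[C@@H]1C[C@H]1C | intermediate
16 | (3R,6E)-6-methyl-7-[(1R,2R)-2-methylcyclopropyl]-3-(propan-2-yl)-3-[(triethylsilyl)oxy]hept-6-enal | O=CC[C@@](O[Si](CC)(CC)CC)(C(C)C)CC/C(C)=C/[C@@H]1C[C@H]1C | intermediate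
17 | enol nonaflate of 16 (C5=C6 E/Z mixture; C6–OSO2C4F9) | FC(F)(F)C(F)(F)C(F)(F)C(F)(F)S(=O)(=O)OC=C[C@@](O[Si](CC)(CC)CC)(C(C)C)CC/C(C)=C/[C@@H]1C[C@H]1C | intermediate (not isolated)
18 | triethyl{[(3S,6E)-6-methyl-7-[(1R,2R)-2-methylcyclopropyl]-3-(propan-2-yl)hept-6-en-1-yn-3-yl]oxy}silane | C#C[C@@](O[Si](CC)(CC)CC)(C(C)C)CC/C(C)=C/[C@@H]1C[C@H]1C | intermediate
19 | triethyl{[(3S,6R,8aR)-6,8a-dimethyl-3-(propan-2-yl)-1,2,3,5,6,8a-hexahydroazulen-3-yl]oxy}silane | C[C@H]1C=C[C@@]2(C)CC[C@](O[Si](CC)(CC)CC)(C(C)C)C2=CC1 | intermediate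
20 | (3S,6R,8aR)-6,8a-dimethyl-3-(propan-2-yl)-1,2,3,5,6,8a-hexahydroazulen-3-ol | C[C@H]1C=C[C@@]2(C)CC[C@](O)(C(C)C)C2=CC1 | intermediate
21 | {[(3S,6R,8aR)-6,8a-dimethyl-3-(propan-2-yl)-1,2,3,5,6,8a-hexahydroazulen-3-yl]oxy}dimethylsilane | C[C@H]1C=C[C@@]2(C)CC[C@](O[SiH](C)C)(C(C)C)C2=CC1 | intermediate
22 | cyclic siloxane from 21: 2,2-dimethyl-1-oxa-2-silacyclopentane spanning C4–O and C6 (Si on C6 β, H5 β) | C[C@H]1C=C[C@@]2(C)CC[C@@]3(C(C)C)O[Si](C)(C)[C@@H](C1)[C@H]23 | intermediate (not isolated)
23 | (3S,3aS,4S,6R,8aR)-6,8a-dimethyl-3-(propan-2-yl)-1,2,3,3a,4,5,6,8a-octahydroazulene-3,4-diol | C[C@H]1C=C[C@@]2(C)CC[C@](O)(C(C)C)[C@@H]2[C@@H](O)C1 | intermediate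
24 | (3S,3aR,6R,8aR)-3-hydroxy-6,8a-dimethyl-3-(propan-2-yl)-2,3,3a,5,6,8a-hexahydroazulen-4(1H)-one | C[C@H]1C=C[C@@]2(C)CC[C@](O)(C(C)C)[C@@H]2C(=O)C1 | intermediate
25 | (3S,3aS,4R,6R,8aR)-6,8a-dimethyl-3-(propan-2-yl)-1,2,3,3a,4,5,6,8a-octahydroazulene-3,4-diol | C[C@H]1C=C[C@@]2(C)CC[C@](O)(C(C)C)[C@@H]2[C@H](O)C1 | intermediate
26 | (3S,3aS,4R,6R,8aR)-3-hydroxy-6,8a-dimethyl-3-(propan-2-yl)-1,2,3,3a,4,5,6,8a-octahydroazulen-4-yl 4-(acetyloxy)benzoate | C[C@H]1C=C[C@@]2(C)CC[C@](O)(C(C)C)[C@@H]2[C@H](OC(=O)c2ccc(OC(C)=O)cc2)C1 | intermediate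
27 | C9–C10 β-epoxide of 26 (epoxide oxygen cis to H5 and the C4 hydroxyl, trans to the C1 methyl) | C[C@H]1[C@H]2O[C@H]2[C@@]3(C)CC[C@](O)(C(C)C)[C@@H]3[C@H](OC(=O)c4ccc(OC(C)=O)cc4)C1 | intermediate
28 | 9α-(phenylselanyl)-10β-(trimethylsilyloxy) derivative of 26 (C9–C10 saturated) | C[C@H]1[C@H]([Se]c2ccccc2)[C@@H](O[Si](C)(C)C)[C@@]3(C)CC[C@](O)(C(C)C)[C@@H]3[C@H](OC(=O)c4ccc(OC(C)=O)cc4)C1 | intermediate (not isolated)
29 | 10β-hydroxy-9α-(phenylselanyl) derivative of 26 (C9–C10 saturated) | C[C@H]1[C@H]([Se]c2ccccc2)[C@@H](O)[C@@]3(C)CC[C@](O)(C(C)C)[C@@H]3[C@H](OC(=O)c4ccc(OC(C)=O)cc4)C1 | intermediate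
30 | selenoxide of 29 (configuration at selenium undefined) | C[C@H]1[C@H]([Se](=O)c2ccccc2)[C@@H](O)[C@@]3(C)CC[C@](O)(C(C)C)[C@@H]3[C@H](OC(=O)c4ccc(OC(C)=O)cc4)C1 | intermediate (not isolated)
31 | (3S,3aS,4R,8R,8aS)-3,8-dihydroxy-6,8a-dimethyl-3-(propan-2-yl)-1,2,3,3a,4,5,8,8a-octahydroazulen-4-yl 4-(acetyloxy)benzoate | CC1=C[C@@H](O)[C@@]2(C)CC[C@](O)(C(C)C)[C@@H]2[C@H](OC(=O)c2ccc(OC(C)=O)cc2)C1 | intermediate
32 | (3S,3aS,4R,8R,8aS)-3-hydroxy-6,8a-dimethyl-8-[(3-methylbutanoyl)oxy]-3-(propan-2-yl)-1,2,3,3a,4,5,8,8a-octahydroazulen-4-yl 4-(acetyloxy)benzoate | CC1=C[C@@H](OC(=O)CC(C)C)[C@@]2(C)CC[C@](O)(C(C)C)[C@@H]2[C@H](OC(=O)c2ccc(OC(C)=O)cc2)C1 | intermediate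
33 | (3S,3aS,4R,8R,8aS)-3-hydroxy-6,8a-dimethyl-8-[(3-methylbutanoyl)oxy]-3-(propan-2-yl)-1,2,3,3a,4,5,8,8a-octahydroazulen-4-yl 4-hydroxybenzoate | CC1=C[C@@H](OC(=O)CC(C)C)[C@@]2(C)CC[C@](O)(C(C)C)[C@@H]2[C@H](OC(=O)c2ccc(O)cc2)C1 | target

## Step count and least certain steps

Total step count: 22 (steps 6 and 7 prepare the cyclopropane fragment). Longest linear sequence: 20 steps, from 1 through steps 1–5 and 8–22.

**Step 11 (key step).** The trisubstituted alkene may enter the oxidative coupling too slowly, so that alkyne oligomerisation or simple cycloisomerisation takes over. The bulky silyloxy group beside the alkyne could also oppose the fold demanded by the cyclopropane and erode selectivity for cleavage of the unsubstituted bond. Fallback: start from 18 and remove the silyl group first (Bu4NF, THF) to give (3S,6E)-6-methyl-7-[(1R,2R)-2-methylcyclopropyl]-3-(propan-2-yl)hept-6-en-1-yn-3-ol F1. The smaller free carbinol is then cyclised with [Rh(CO)2Cl]2 or, by the mechanistically distinct ruthenacyclopentene pathway, with [CpRu(MeCN)3]PF6. The product is 20, where the route is rejoined one step later.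

**Step 14 (tethered hydrosilylation and oxidation).** The C4-bound Si–H can also reach the less substituted C9=C10 alkene across the concave face of the diene, so addition there may compete, or the 5-endo addition to the hindered C5=C6 may stall. Fallback: start from 19 and reach 24 by an epoxide rearrangement.
- Dioxirane epoxidation (KHSO5, K2CO3 buffer, the fructose-derived ketone 1,2:4,5-di-O-isopropylidene-β-D-erythro-2,3-hexodiulo-2,6-pyranose or its enantiomer) is selective for trisubstituted over cis-disubstituted alkenes. It should attack C5=C6 on the α-face, which is not blocked by the silyloxy group, to give the 5α,6α-epoxide of 19 F2.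
- BF3·OEt2 at −78 °C then induces a Meinwald rearrangement. The silyloxy group is anti to the breaking C5–O bond, so no carbon group on C4 is aligned for a semipinacol shift, and H6 migrates to the β-face of C5 to give (3S,3aR,6R,8aR)-6,8a-dimethyl-3-(propan-2-yl)-3-[(triethylsilyl)oxy]-2,3,3a,5,6,8a-hexahydroazulen-4(1H)-one F3. Ring contraction by C7 migration is the competing pathway to watch.
- Buffered HF·pyridine removes the silyl group and gives 24.

**Step 10 (alkyne from aldehyde).** The enolate of the β-silyloxy aldehyde may lose the silyloxy group (β-elimination) before O-sulfonylation, or deprotonation at the neopentyl CH2 may be slow. Fallback: start from 16 and trap the potassium enolate at −78 °C (KN(SiMe3)2, N-(5-chloropyridin-2-yl)bis(trifluoromethanesulfonyl)imide, THF) as (6E)-6-methyl-7-[(1R,2R)-2-methylcyclopropyl]-3-(propan-2-yl)-3-[(triethylsilyl)oxy]hepta-1,6-dien-1-yl trifluoromethanesulfonate F4, which is isolated. Elimination in a separate operation with LiN(iPr)2 at −78 to 0 °C returns to 18.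

**Step 18 (epoxidation face).** The peracid may attack C9=C10 from the α-face if the ring adopts a conformation in which the C1 methyl no longer shields it; the selenide sequence would then give the wrong C10 epimer. Fallback: start from 26 and let the electrophile take the more accessible face while oxygen enters from the other. NBS in aqueous 1,2-dimethoxyethane should give the 10α-bromo-9β-hydroxy derivative of 26 F5 (water attacks the bromonium ion at the less hindered C9). DBU in CH2Cl2 then closes the β-epoxide 27 by intramolecular displacement.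

## Further compounds

F1 | step 11 | (3S,6E)-6-methyl-7-[(1R,2R)-2-methylcyclopropyl]-3-(propan-2-yl)hept-6-en-1-yn-3-ol | C#C[C@@](O)(C(C)C)CC/C(C)=C/[C@@H]1C[C@H]1C
F2 | step 14 | 5α,6α-epoxide of 19 (epoxide oxygen trans to the C4 silyloxy group) | C[C@H]1C=C[C@@]2(C)CC[C@](O[Si](CC)(CC)CC)(C(C)C)[C@]23O[C@@H]3C1
F3 | step 14 | (3S,3aR,6R,8aR)-6,8a-dimethyl-3-(propan-2-yl)-3-[(triethylsilyl)oxy]-2,3,3a,5,6,8a-hexahydroazulen-4(1H)-one | C[C@H]1C=C[C@@]2(C)CC[C@](O[Si](CC)(CC)CC)(C(C)C)[C@@H]2C(=O)C1
F4 | step 10 | (6E)-6-methyl-7-[(1R,2R)-2-methylcyclopropyl]-3-(propan-2-yl)-3-[(triethylsilyl)oxy]hepta-1,6-dien-1-yl trifluoromethanesulfonate (E/Z mixture at the enol double bond) | FC(F)(F)S(=O)(=O)OC=C[C@@](O[Si](CC)(CC)CC)(C(C)C)CC/C(C)=C/[C@@H]1C[C@H]1C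
F5 | step 18 | 10α-bromo-9β-hydroxy derivative of 26 (C9–C10 saturated) | C[C@H]1[C@@H](O)[C@H](Br)[C@@]3(C)CC[C@](O)(C(C)C)[C@@H]3[C@H](OC(=O)c4ccc(OC(C)=O)cc4)C1
A1 | alternative 1 | cis-anti-cis tricyclic bis(trimethylsilyloxy) photoadduct with C4 ketone | C[C@]12CCC(=O)[C@H]1[C@]1(O[Si](C)(C)C)CC(C)C[C@]21O[Si](C)(C)C
A2 | alternative 2 | bicyclic cycloheptadiene with C6 methyl ester, C10 silyl ether and quaternary C1 | CC1=C[C@@H](O[Si](C)(C)C(C)(C)C)[C@@]2(C)CC[C@](O[Si](CC)(CC)CC)(C(C)C)C2=C(C(=O)OC)C1
A3 | alternative 3 | bicyclo[5.3.0]decenone with C10 ketone and C6 silyl enol ether | CC1CC(=O)[C@@]2(C)CC[C@](O[Si](CC)(CC)CC)(C(C)C)[C@@H]2C(O[Si](C(C)C)(C(C)C)C(C)C)=C1
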